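The readings are simulated with made-up constants.

Slowness is the first thing the readings show: over days in the zeta run, target and isomer of the product A together account for less and less of the charge.

| flask | starting material | remark | time |
|---|---|---|---|
| zeta | 10 mM | run made earlier |  |
| theta | 40 mM | run made earlier |  |
| flask | 20 mM |  | 15 d |

| run | time / d | target / % | isomer of the product A / % |
|---|---|---|---|
| zeta | 1.04 | 76.3 | 13.5 |
| zeta | 2.00 | 72.0 | 11.5 |
| zeta | 5.00 | 67.3 | 6.9 |
| zeta | 12.0 | 62.7 | 3.9 |
| theta | 3.00 | 85.6 | 8.1 |
| theta | 6.00 | 88.3 | 4.8 |
| theta | 10.0 | 88.5 | 2.0 |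
| theta | 12.0 | 89.1 | 2.2 |

(standard deviation of a reading: 0.5 percentage points)

- ratio of target to isomer of the product A at 12 min
- ratio of target to isomer of the product A at 15 d
- which of target and isomer of the product A there is more of at 15 d

- a reading or a percentage of target counts all its forms, free or not

The last rows come first. At 12.0 d the zeta run lacks 33.4% of its charge, and at 12.0 d the theta run lacks 8.70%, so as shares the two runs disagree. Multiplied by the charges, 10 mM and 40 mM, the same rows give 3.34 mM and 3.48 mM. The rows above repeat this, with 2.58 mM at 5.00 d in zeta and 2.76 mM at 6.00 d in theta. The shortfall therefore reads as an amount, not a share, and the missing amount M, the mean of the two last rows, is 3.41 mM.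

For the flask at 20 mM, M is 17.1% of the charge, which leaves 83.0% for target and isomer together. Taking the last theta isomer reading, 2.2%, as the isomer's level gives a ratio of 36.7 at 15 d, with target ahead. That small denominator carries a scatter of 0.5 percentage points, so it is the reading to watch. The ratio at 12 min, a selectivity factor, stands before any row: the first zeta row, at 1.04 d, reads 5.65 but already lacks 10.2% of its charge, so it is a rough guide and no early reading.

The forecast judges that “only a limited free pool of target decays, while the rest is protected”. It gives 5.6 (4.5 to 7) at 12 min and 33 (21 to 50) at 15 d, with target ahead, so its late ratio stands lower than the reckoning here.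

The flask gives 5.56 at 12 min and 45.8 at 15 d, with target ahead, at 80.7% against 1.76% of the isomer of the product A.

    starting material ⇌ target (K = 13.0, k = 4.80 × 10⁻⁵ /s)
    starting material ⇌ isomer of the product A (K = 3.00, k = 8.60 × 10⁻⁶ /s)
    target ⇌ isomer of the product B (K = 3.60, k = 1.10 × 10⁻⁵ /s)
    crystals ⇌ target, rate k4*(cs4 - [target]) while solid is left; crystals form when [target] > cs4 (solubility = 0.970 mM, k = 9.50 × 10⁻⁴ /s)

At 15 d the flask holds 75.8% as crystals, counted in target, and 17.1% as isomer of the product B, which is 3.42 mM beside an M of 3.41 mM. For the neighbouring flask charged with 5.0 mM, M comes to 68.2% of the charge, and at 15 d that flask holds 68.5% as isomer of the product B.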